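## Retrosynthetic overview

1. The target comes from the macrocyclic C3 ketone by a catalyst-controlled CBS reduction in the last step.
2. The 14-membered ring, the only ring, is closed second to last at C5–C6 by an intramolecular allyl–alkenyl Suzuki–Miyaura coupling of an allylic carbonate with an alkenylboronate.
3. The C11 acetate and C12 tertiary alcohol come from a Shi epoxide on the farnesyl-derived E-olefin, opened by water at the tertiary carbon with inversion and then O-acetylated.
4. C1 and the C1–C2 bond come from the key step, an enantioconvergent amine-catalysed SN2' alkylation of a racemic Morita–Baylis–Hillman (MBH) carbonate with a boryl-substituted 2-silyloxydiene.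
5. The fragments are a C12 aldehyde from (2E,6E)-farnesyl acetate plus methyl acrylate, and a C5 boryl enone from 3-methylbut-3-en-2-one.

Assumption: ring locants C1–C14 are those of the target name methyl 2-[(1R,3S,4E,7E,11S,12R)-11-acetoxy-3,12-dihydroxy-4,8,12-trimethylcyclotetradeca-4,7-dien-1-yl]prop-2-enoate, and "pinacolboryl" means 4,4,5,5-tetramethyl-1,3,2-dioxaborolan-2-yl.

## Route

Step 1
Reactants: 1 (2E,6E)-farnesyl acetate
Product: 3 racemic (2E,6E)-10,11-epoxyfarnesol, via bromohydrin acetate 2 (not isolated)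
Conditions: NBS (1.1 equiv), THF/H2O (2:1), 0 °C; then K2CO3 (3 equiv), MeOH, rt
Reagents that add atoms: water, O; N-bromosuccinimide, O=C1CCC(=O)N1Br (its bromine is held only in 2)
Why: van Tamelen terminal-selective bromohydrin formation followed by base-induced epoxide closure with concurrent acetate methanolysis; the racemic stereocentre is erased in step 2.

Step 2
Reactants: 3 racemic (2E,6E)-10,11-epoxyfarnesol
Product: 5 (4E,8E)-10-hydroxy-4,8-dimethyldeca-4,8-dienal, via triol 4 (not isolated)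
Conditions: H5IO6 (1.3 equiv), THF/H2O, 0 °C, 1 h
Reagents that add atoms: water, O (its oxygen is held only in 4 and leaves in acetone)
Why: acid-mediated epoxide hydration then Malaprade glycol cleavage releases acetone and the aldehyde without touching the two trisubstituted olefins or the allylic alcohol.

Step 3
Reactants: 5 (4E,8E)-10-hydroxy-4,8-dimethyldeca-4,8-dienal; 6 methyl acrylate
Product: 7 racemic methyl (6E,10E)-3,12-dihydroxy-6,10-dimethyl-2-methylidenedodeca-6,10-dienoate
Conditions: DABCO (1.0 equiv), MeOH, rt, 4 d (6 in fivefold excess)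
Reagents that add atoms: none
Why: Morita–Baylis–Hillman reaction of an unhindered aliphatic aldehyde installs the α-methylene ester directly; the carbinol centre may be racemic because step 9 is enantioconvergent.

Step 4
Reactants: 7 racemic methyl (6E,10E)-3,12-dihydroxy-6,10-dimethyl-2-methylidenedodeca-6,10-dienoate
Product: 8 racemic methyl (6E,10E)-3,12-bis[(tert-butoxycarbonyl)oxy]-6,10-dimethyl-2-methylidenedodeca-6,10-dienoate
Conditions: Boc2O (2.6 equiv), DMAP (0.2 equiv), CH2Cl2, 0 °C to rt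
Reagents that add atoms: di-tert-butyl dicarbonate, CC(C)(C)OC(=O)OC(=O)OC(C)(C)C
Why: DMAP-catalysed O-acylation turns both alcohols into tert-butyl carbonates, one as the MBH leaving group for step 9 and the other as the allyl donor for step 12 that also deactivates its neighbouring olefin for step 5.

Step 5
Reactants: 8 racemic methyl (6E,10E)-3,12-bis[(tert-butoxycarbonyl)oxy]-6,10-dimethyl-2-methylidenedodeca-6,10-dienoate
Product: 9 methyl (6S,7S,10E)-3,12-bis[(tert-butoxycarbonyl)oxy]-6,7-epoxy-6,10-dimethyl-2-methylidenedodec-10-enoate (1:1 mixture of C3 epimers)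
Conditions: ent-Shi ketone (1,2:4,5-di-O-isopropylidene-β-L-erythro-2,3-hexodiulo-2,6-pyranose, 0.3 equiv), Oxone (2KHSO5·KHSO4·K2SO4, 1.4 equiv KHSO5), K2CO3, Bu4NHSO4, Na2B4O7/Na2EDTA buffer, MeCN/DMM/H2O, 0 °C, 2 h
Reagents that add atoms: potassium peroxymonosulfate, [K+].[O-]S(=O)(=O)OO
Why: Shi asymmetric epoxidation through the spiro dioxirane transition state attacks only the electron-rich internal E-trisubstituted olefin (the acrylate and the carbonate-bearing allylic olefin are deactivated), and the L-series ketone gives the (6S,7S) epoxide, the first non-racemic stereocentres.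

Step 6
Reactants: 10 3-methylbut-3-en-2-one
Product: 12 (3E)-4-bromo-3-methylbut-3-en-2-one, via dibromoketone 11 (not isolated)
Conditions: Br2 (1.0 equiv), CH2Cl2, -78 to 0 °C; then Et3N (1.5 equiv), 0 °C to rt; distillation
Reagents that add atoms: bromine, BrBr
Why: bromine addition then dehydrobromination toward the more acidic CHBr hydrogen gives the β-bromoenone, with the E isomer (Br trans to acetyl) expected to predominate and purified by distillation.

Step 7
Reactants: 12 (3E)-4-bromo-3-methylbut-3-en-2-one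
Product: 13 (3E)-3-methyl-4-(pinacolboryl)but-3-en-2-one
Conditions: B2pin2 (1.1 equiv), PdCl2(dppf) (3 mol %), KOAc (3 equiv), 1,4-dioxane, 80 °C
Reagents that add atoms: bis(pinacolato)diboron, CC1(C)OB(OC1(C)C)B1OC(C)(C)C(C)(C)O1
Why: Miyaura borylation of an alkenyl bromide proceeds with retention of olefin geometry.

Step 8
Reactants: 13 (3E)-3-methyl-4-(pinacolboryl)but-3-en-2-one
Product: 14 trimethyl{[(3E)-3-methyl-4-(pinacolboryl)buta-1,3-dien-2-yl]oxy}silane
Conditions: TMSOTf (1.2 equiv), Et3N (1.5 equiv), Et2O, -78 to 0 °C; pentane extraction, used at once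
Reagents that add atoms: trimethylsilyl trifluoromethanesulfonate, C[Si](C)(C)OS(=O)(=O)C(F)(F)F
Why: soft enolisation gives a single 2-silyloxydiene because the acetyl methyl carries the only enolisable hydrogens.

Step 9
Reactants: 9 methyl (6S,7S,10E)-3,12-bis[(tert-butoxycarbonyl)oxy]-6,7-epoxy-6,10-dimethyl-2-methylidenedodec-10-enoate (1:1 mixture of C3 epimers); 14 trimethyl{[(3E)-3-methyl-4-(pinacolboryl)buta-1,3-dien-2-yl]oxy}silane
Product: 15 methyl (3R,6S,7S,10E)-12-[(tert-butoxycarbonyl)oxy]-6,7-epoxy-6,10-dimethyl-2-methylidene-3-[(3E)-3-methyl-2-oxo-4-(pinacolboryl)but-3-en-1-yl]dodec-10-enoate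
Conditions: β-isocupreidine or α-isocupreine (20 mol %, whichever gives the 3R product), 14 (2.0 equiv), 4 Å MS, toluene, 25 °C, 48 h
Reagents that add atoms: none
Why: Proposed new method: an enantioconvergent Lewis-base-catalysed allylic alkylation in which the bridgehead nitrogen of the catalyst adds SN2' to either C3 epimer of 9 and expels CO2 and tert-butoxide to give one allylammonium ion, the tert-butoxide desilylates 14 to an ammonium dienolate ion pair held by the catalyst's phenolic OH, and the dienolate CH2 terminus attacks the γ-carbon SN2' on one face to form the C1–C2 bond, set C1 (3R) and release the amine; the closest known reaction type is the cinchona-amine-catalysed SN2'–SN2' alkylation of aryl MBH carbonates with stabilised carbon pronucleophiles, which has not been shown for an aliphatic MBH carbonate paired with an unstabilised ketone enolsilane.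

Step 10
Reactants: 15 methyl (3R,6S,7S,10E)-12-[(tert-butoxycarbonyl)oxy]-6,7-epoxy-6,10-dimethyl-2-methylidene-3-[(3E)-3-methyl-2-oxo-4-(pinacolboryl)but-3-en-1-yl]dodec-10-enoate
Product: 16 methyl (3R,6R,7S,10E)-12-[(tert-butoxycarbonyl)oxy]-6,7-dihydroxy-6,10-dimethyl-2-methylidene-3-[(3E)-3-methyl-2-oxo-4-(pinacolboryl)but-3-en-1-yl]dodec-10-enoate
Conditions: HClO4 (0.5 M aq, 0.3 equiv), THF/H2O (3:1), 0 °C, 2 h
Reagents that add atoms: water, O
Why: acid-catalysed borderline-SN2 epoxide hydrolysis, with water attacking the tertiary carbon anti to the leaving oxygen, inverts that centre (6S to 6R, ring C12) and retains the secondary one (7S, ring C11), giving the required anti diol.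

Step 11
Reactants: 16 methyl (3R,6R,7S,10E)-12-[(tert-butoxycarbonyl)oxy]-6,7-dihydroxy-6,10-dimethyl-2-methylidene-3-[(3E)-3-methyl-2-oxo-4-(pinacolboryl)but-3-en-1-yl]dodec-10-enoate
Product: 17 methyl (3R,6R,7S,10E)-7-acetoxy-12-[(tert-butoxycarbonyl)oxy]-6-hydroxy-6,10-dimethyl-2-methylidene-3-[(3E)-3-methyl-2-oxo-4-(pinacolboryl)but-3-en-1-yl]dodec-10-enoate
Conditions: Ac2O (1.5 equiv), pyridine (3 equiv), DMAP (5 mol %), CH2Cl2, 0 °C
Reagents that add atoms: acetic anhydride, CC(=O)OC(C)=O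
Why: nucleophile-catalysed acetylation takes place only at the secondary hydroxyl because the tertiary carbinol is too hindered, and no other free hydroxyl is present at this stage.

Step 12
Reactants: 17 methyl (3R,6R,7S,10E)-7-acetoxy-12-[(tert-butoxycarbonyl)oxy]-6-hydroxy-6,10-dimethyl-2-methylidene-3-[(3E)-3-methyl-2-oxo-4-(pinacolboryl)but-3-en-1-yl]dodec-10-enoate
Product: 18 methyl 2-[(1R,4E,7E,11S,12R)-11-acetoxy-12-hydroxy-4,8,12-trimethyl-3-oxocyclotetradeca-4,7-dien-1-yl]prop-2-enoate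
Conditions: Pd2(dba)3 (10 mol %), P(2-furyl)3 (40 mol %), THF, 50 °C, syringe-pump addition to 1 mM
Reagents that add atoms: none
Why: intramolecular allyl–alkenyl Suzuki–Miyaura coupling in which zerovalent palladium ionises only the primary allylic carbonate, the released tert-butoxide activates the boronate for transmetalation, and reductive elimination at the unhindered allyl terminus closes the 14-membered ring with both E olefins retained.

Step 13
Reactants: 18 methyl 2-[(1R,4E,7E,11S,12R)-11-acetoxy-12-hydroxy-4,8,12-trimethyl-3-oxocyclotetradeca-4,7-dien-1-yl]prop-2-enoate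
Product: 19 methyl 2-[(1R,3S,4E,7E,11S,12R)-11-acetoxy-3,12-dihydroxy-4,8,12-trimethylcyclotetradeca-4,7-dien-1-yl]prop-2-enoate (CNP0201062.1)
Conditions: (R)-2-methyl-CBS-oxazaborolidine (0.3 equiv), catecholborane (3 equiv), toluene/CH2Cl2, -78 °C; MeOH, then pH 7 buffer
Reagents that add atoms: none
Why: Corey–Bakshi–Shibata reduction in which the α-methyl alkenyl group acts as the large substituent, so the (R)-catalyst delivers hydride to give the 3S allylic alcohol under catalyst control while ester, acetate and acrylate are inert to catecholborane at low temperature; the neutral work-up avoids δ-lactonisation.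

## Compound list

1 | (2E,6E)-farnesyl acetate | CC(C)=CCC/C(C)=C/CC/C(C)=C/COC(C)=O | starting material
2 | (2E,6E)-10-bromo-11-hydroxy-3,7,11-trimethyldodeca-2,6-dien-1-yl acetate (racemic, not isolated) | CC(C)(O)C(Br)CC/C(C)=C/CC/C(C)=C/COC(C)=O | intermediate
3 | (2E,6E)-10,11-epoxy-3,7,11-trimethyldodeca-2,6-dien-1-ol (racemic) | CC1(C)OC1CC/C(C)=C/CC/C(C)=C/CO | intermediate
4 | (2E,6E)-3,7,11-trimethyldodeca-2,6-diene-1,10,11-triol (racemic, not isolated) | CC(C)(O)C(O)CC/C(C)=C/CC/C(C)=C/CO | intermediate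
5 | (4E,8E)-10-hydroxy-4,8-dimethyldeca-4,8-dienal | O=CCC/C(C)=C/CC/C(C)=C/CO | intermediate
6 | methyl acrylate | C=CC(=O)OC | starting material
7 | methyl (6E,10E)-3,12-dihydroxy-6,10-dimethyl-2-methylidenedodeca-6,10-dienoate (racemic) | C=C(C(=O)OC)C(O)CC/C(C)=C/CC/C(C)=C/CO | intermediate
8 | methyl (6E,10E)-3,12-bis[(tert-butoxycarbonyl)oxy]-6,10-dimethyl-2-methylidenedodeca-6,10-dienoate (racemic) | C=C(C(=O)OC)C(OC(=O)OC(C)(C)C)CC/C(C)=C/CC/C(C)=C/COC(=O)OC(C)(C)C | intermediate
9 | methyl (6S,7S,10E)-3,12-bis[(tert-butoxycarbonyl)oxy]-6,7-epoxy-6,10-dimethyl-2-methylidenedodec-10-enoate (1:1 C3 epimers) | C=C(C(=O)OC)C(OC(=O)OC(C)(C)C)CC[C@]1(C)O[C@H]1CC/C(C)=C/COC(=O)OC(C)(C)C | intermediate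
10 | 3-methylbut-3-en-2-one | CC(=O)C(C)=C | starting material
11 | 3,4-dibromo-3-methylbutan-2-one (racemic, not isolated) | CC(=O)C(C)(Br)CBr | intermediate
12 | (3E)-4-bromo-3-methylbut-3-en-2-one | CC(=O)/C(C)=C/Br | intermediate
13 | (3E)-3-methyl-4-(pinacolboryl)but-3-en-2-one | CC(=O)/C(C)=C/B1OC(C)(C)C(C)(C)O1 | intermediate
14 | trimethyl{[(3E)-3-methyl-4-(pinacolboryl)buta-1,3-dien-2-yl]oxy}silane | C=C(O[Si](C)(C)C)/C(C)=C/B1OC(C)(C)C(C)(C)O1 | intermediate
15 | methyl (3R,6S,7S,10E)-12-[(tert-butoxycarbonyl)oxy]-6,7-epoxy-6,10-dimethyl-2-methylidene-3-[(3E)-3-methyl-2-oxo-4-(pinacolboryl)but-3-en-1-yl]dodec-10-enoate | C=C(C(=O)OC)[C@@H](CC(=O)/C(C)=C/B1OC(C)(C)C(C)(C)O1)CC[C@]2(C)O[C@H]2CC/C(C)=C/COC(=O)OC(C)(C)C | intermediate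
16 | methyl (3R,6R,7S,10E)-12-[(tert-butoxycarbonyl)oxy]-6,7-dihydroxy-6,10-dimethyl-2-methylidene-3-[(3E)-3-methyl-2-oxo-4-(pinacolboryl)but-3-en-1-yl]dodec-10-enoate | C=C(C(=O)OC)[C@@H](CC(=O)/C(C)=C/B1OC(C)(C)C(C)(C)O1)CC[C@@](C)(O)[C@@H](O)CC/C(C)=C/COC(=O)OC(C)(C)C | intermediate
17 | methyl (3R,6R,7S,10E)-7-acetoxy-12-[(tert-butoxycarbonyl)oxy]-6-hydroxy-6,10-dimethyl-2-methylidene-3-[(3E)-3-methyl-2-oxo-4-(pinacolboryl)but-3-en-1-yl]dodec-10-enoate | C=C(C(=O)OC)[C@@H](CC(=O)/C(C)=C/B1OC(C)(C)C(C)(C)O1)CC[C@@](C)(O)[C@@H](OC(C)=O)CC/C(C)=C/COC(=O)OC(C)(C)C | intermediate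
18 | methyl 2-[(1R,4E,7E,11S,12R)-11-acetoxy-12-hydroxy-4,8,12-trimethyl-3-oxocyclotetradeca-4,7-dien-1-yl]prop-2-enoate | C=C(C(=O)OC)[C@@H]1CC[C@@](C)(O)[C@@H](OC(C)=O)CC/C(C)=C/C/C=C(\C)C(=O)C1 | intermediate
19 | methyl 2-[(1R,3S,4E,7E,11S,12R)-11-acetoxy-3,12-dihydroxy-4,8,12-trimethylcyclotetradeca-4,7-dien-1-yl]prop-2-enoate | C=C(C(=O)OC)[C@@H]1CC[C@@](C)(O)[C@@H](OC(C)=O)CC/C(C)=C/C/C=C(\C)[C@@H](O)C1 | target

## Step count and risks

Total steps: 13. Longest linear sequence: 10 (steps 1–5, then 9–13); steps 6–8 are a three-step side branch.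

**Step 9 (the proposed new alkylation).** It may fail through low reactivity of the aliphatic MBH carbonate, O-allylation or proton transfer by the basic unstabilised dienolate, or low enantioselectivity. The sense of induction is set by the choice of catalyst pseudoenantiomer. The fallback uses known chemistry, sets out from 13 and 9, and comes back at 15. Ketone 13 is carboxylated (LiHMDS, THF, -78 °C; CO2; cold acidic work-up) to (4E)-4-methyl-3-oxo-5-(pinacolboryl)pent-4-enoic acid F1. F1 is then used at once in the established amine-catalysed decarboxylative allylic alkylation of MBH carbonates with β-keto acids (β-isocupreidine or α-isocupreine, or else (DHQD)2PHAL or (DHQ)2PHAL, with the pseudoenantiomer chosen for the required face; toluene/CHCl3, rt). The stabilised β-keto carboxylate lies within the usual pronucleophile range; C-alkylation and loss of CO2 give 15.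

**Step 12 (macrocyclic sp3–sp2 Suzuki coupling).** It may fail through oligomerisation, slow transmetalation of the electron-poor alkenylboronate, or allyl scrambling. The fallback closes the ring at C4=C5 by metathesis instead; it sets out from 9 and 10 and comes back at 18.
- Enone 10 is silylated (TMSOTf, Et3N) to trimethyl[(3-methylbuta-1,3-dien-2-yl)oxy]silane F2.
- F2 and 9 under the step 9 conditions give methyl (3R,6S,7S,10E)-12-[(tert-butoxycarbonyl)oxy]-6,7-epoxy-6,10-dimethyl-2-methylidene-3-(3-methyl-2-oxobut-3-en-1-yl)dodec-10-enoate F3.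
- Hydrolysis as in step 10 gives methyl (3R,6R,7S,10E)-12-[(tert-butoxycarbonyl)oxy]-6,7-dihydroxy-6,10-dimethyl-2-methylidene-3-(3-methyl-2-oxobut-3-en-1-yl)dodec-10-enoate F4.
- Acetylation as in step 11 gives methyl (3R,6R,7S,10E)-7-acetoxy-12-[(tert-butoxycarbonyl)oxy]-6-hydroxy-6,10-dimethyl-2-methylidene-3-(3-methyl-2-oxobut-3-en-1-yl)dodec-10-enoate F5.
- Intermolecular Stille coupling of the allylic carbonate with tributyl(vinyl)stannane (Pd2(dba)3, P(2-furyl)3, LiCl, DMF, rt) gives methyl (3R,6R,7S,10E)-7-acetoxy-6-hydroxy-6,10-dimethyl-2-methylidene-3-(3-methyl-2-oxobut-3-en-1-yl)tetradeca-10,13-dienoate F6.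
- Ring-closing metathesis of F6 (second-generation Hoveyda–Grubbs catalyst RuCl2(H2IMes)(=CH-C6H4-2-OiPr), 1,4-benzoquinone, toluene, 80 °C, 1 mM) joins the isopropenyl ketone and the terminal vinyl group. The more hindered acrylate methylene stays out, and the conjugated E-enone 18 is formed with loss of ethylene.

**Step 13 (CBS reduction on the macrocycle).** The ring conformation may override catalyst control, or the δ-hydroxy ester may lactonise. The fallback sets C3 before ring closure; it sets out from 17 and comes back at 19.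
- The same CBS reduction on the acyclic enone 17 gives methyl (3R,6R,7S,10E)-7-acetoxy-12-[(tert-butoxycarbonyl)oxy]-6-hydroxy-3-[(2S,3E)-2-hydroxy-3-methyl-4-(pinacolboryl)but-3-en-1-yl]-6,10-dimethyl-2-methylidenedodec-10-enoate F7.
- Silylation of the secondary alcohol (TESCl, imidazole, DMF, 0 °C) gives methyl (3R,6R,7S,10E)-7-acetoxy-12-[(tert-butoxycarbonyl)oxy]-6-hydroxy-6,10-dimethyl-2-methylidene-3-[(2S,3E)-3-methyl-4-(pinacolboryl)-2-[(triethylsilyl)oxy]but-3-en-1-yl]dodec-10-enoate F8.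
- Ring closure under the step 12 conditions gives methyl 2-[(1R,3S,4E,7E,11S,12R)-11-acetoxy-12-hydroxy-4,8,12-trimethyl-3-[(triethylsilyl)oxy]cyclotetradeca-4,7-dien-1-yl]prop-2-enoate F9.
- HF·pyridine in THF/pyridine at 0 °C removes the silyl group to give 19.

Further compounds

F1 | step 9 | (4E)-4-methyl-3-oxo-5-(pinacolboryl)pent-4-enoic acid | OC(=O)CC(=O)/C(C)=C/B1OC(C)(C)C(C)(C)O1
F2 | step 12 | trimethyl[(3-methylbuta-1,3-dien-2-yl)oxy]silane | C=C(C)C(=C)O[Si](C)(C)C
F3 | step 12 | methyl (3R,6S,7S,10E)-12-[(tert-butoxycarbonyl)oxy]-6,7-epoxy-6,10-dimethyl-2-methylidene-3-(3-methyl-2-oxobut-3-en-1-yl)dodec-10-enoate | C=C(C(=O)OC)[C@@H](CC(=O)C(C)=C)CC[C@]1(C)O[C@H]1CC/C(C)=C/COC(=O)OC(C)(C)C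
F4 | step 12 | methyl (3R,6R,7S,10E)-12-[(tert-butoxycarbonyl)oxy]-6,7-dihydroxy-6,10-dimethyl-2-methylidene-3-(3-methyl-2-oxobut-3-en-1-yl)dodec-10-enoate | C=C(C(=O)OC)[C@@H](CC(=O)C(C)=C)CC[C@@](C)(O)[C@@H](O)CC/C(C)=C/COC(=O)OC(C)(C)C
F5 | step 12 | methyl (3R,6R,7S,10E)-7-acetoxy-12-[(tert-butoxycarbonyl)oxy]-6-hydroxy-6,10-dimethyl-2-methylidene-3-(3-methyl-2-oxobut-3-en-1-yl)dodec-10-enoate | C=C(C(=O)OC)[C@@H](CC(=O)C(C)=C)CC[C@@](C)(O)[C@@H](OC(C)=O)CC/C(C)=C/COC(=O)OC(C)(C)C
F6 | step 12 | methyl (3R,6R,7S,10E)-7-acetoxy-6-hydroxy-6,10-dimethyl-2-methylidene-3-(3-methyl-2-oxobut-3-en-1-yl)tetradeca-10,13-dienoate | C=C(C(=O)OC)[C@@H](CC(=O)C(C)=C)CC[C@@](C)(O)[C@@H](OC(C)=O)CC/C(C)=C/CC=C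
F7 | step 13 | methyl (3R,6R,7S,10E)-7-acetoxy-12-[(tert-butoxycarbonyl)oxy]-6-hydroxy-3-[(2S,3E)-2-hydroxy-3-methyl-4-(pinacolboryl)but-3-en-1-yl]-6,10-dimethyl-2-methylidenedodec-10-enoate | C=C(C(=O)OC)[C@@H](C[C@H](O)/C(C)=C/B1OC(C)(C)C(C)(C)O1)CC[C@@](C)(O)[C@@H](OC(C)=O)CC/C(C)=C/COC(=O)OC(C)(C)C
F8 | step 13 | methyl (3R,6R,7S,10E)-7-acetoxy-12-[(tert-butoxycarbonyl)oxy]-6-hydroxy-6,10-dimethyl-2-methylidene-3-[(2S,3E)-3-methyl-4-(pinacolboryl)-2-[(triethylsilyl)oxy]but-3-en-1-yl]dodec-10-enoate | C=C(C(=O)OC)[C@@H](C[C@H](O[Si](CC)(CC)CC)/C(C)=C/B1OC(C)(C)C(C)(C)O1)CC[C@@](C)(O)[C@@H](OC(C)=O)CC/C(C)=C/COC(=O)OC(C)(C)C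
F9 | step 13 | methyl 2-[(1R,3S,4E,7E,11S,12R)-11-acetoxy-12-hydroxy-4,8,12-trimethyl-3-[(triethylsilyl)oxy]cyclotetradeca-4,7-dien-1-yl]prop-2-enoate | C=C(C(=O)OC)[C@@H]1CC[C@@](C)(O)[C@@H](OC(C)=O)CC/C(C)=C/C/C=C(\C)[C@@H](O[Si](CC)(CC)CC)C1
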